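**Strategy.** The route rests on cutting the C7–C11 bond of the γ-lactone (ring atoms C7, C8, O, C12, C11). The key step exploits that C7 is the end of a ring 4,6-diene next to the C8 carbinol of a ten-membered 1(10)-cis,4-trans,6-cis triene. A stannyl radical adds to the C8 propiolate, the vinyl radical at C11 closes 5-exo onto C7, and the C4–C6 allyl radical is reduced at C6. One operation thus forms the lactone ring, the C11=C13 methylene (after destannylation), the trans C7/C8 junction and the isolated 4,5-trans alkene. The precursor is the macrocyclic trienyl propiolate, made by olefination and ring-closing metathesis.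

Key step: step 11

Remark: germacrane numbering is used (ring C1–C10, C14 on C10, C15 on C4, lactone carbons C11–C13); cis and trans for ring alkenes refer to the two ring bonds; (R)-2-vinyloxirane is taken as purchasable in enantiopure form.

Step 1
Reactants: 1 propargyl alcohol; 2 2-(2-bromoethyl)-1,3-dioxolane
Product: 5 (Z)-2-[2-(1,3-dioxolan-2-yl)ethyl]-3-iodoprop-2-en-1-ol (iodine cis to CH2OH), via Grignard reagent 3 (not isolated), via alkenylmagnesium bromide 4 (not isolated)
Conditions: 2 (2.5 equiv), Mg, THF, 23 °C; then 1, CuI (10 mol %), THF, −10 to 23 °C; then I2, −78 to 0 °C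
Reagents that add atoms: iodine, II
Why: Copper-catalysed anti-carbomagnesiation of propargyl alcohol (alkoxide-directed, alkyl to C2, magnesium to C3 cis to CH2O) followed by iodinolysis with retention should give the Z-iodide, which fixes the later trans C4=C5 ring alkene.

Step 2
Reactants: 5 (Z)-iodo allylic alcohol
Product: 6 (Z)-tert-butyl{[2-[2-(1,3-dioxolan-2-yl)ethyl]-3-iodoprop-2-enyl]oxy}dimethylsilane
Conditions: TBSCl, imidazole, DMF, 0 to 23 °C
Reagents that add atoms: tert-butyldimethylsilyl chloride, CC(C)(C)[Si](C)(C)Cl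
Why: Standard silylation of a primary alcohol; the TBS ether masks C15–OH until the key step.

Step 3
Reactants: 6 (Z)-iodo silyl ether; 7 tributyl(vinyl)stannane
Product: 8 (Z)-tert-butyl{[2-[2-(1,3-dioxolan-2-yl)ethyl]penta-2,4-dienyl]oxy}dimethylsilane
Conditions: Pd(PPh3)4 (5 mol %), CuI (10 mol %), DMF, 50 °C
Reagents that add atoms: none
Why: Stille coupling proceeds with retention at the alkenyl iodide, so the new vinyl group (C6) ends cis to CH2OTBS.

Step 4
Reactants: 8 dienyl dioxolane
Product: 9 (Z)-4-[(tert-butyldimethylsilyloxy)methyl]hepta-4,6-dienal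
Conditions: Er(OTf)3 (5 mol %), wet MeNO2, 23 °C
Reagents that add atoms: water, O
Why: Lewis-acid-catalysed acetal hydrolysis under near-neutral conditions should free the C1 aldehyde while the primary TBS ether and the diene survive.

Step 5
Reactants: 10 (R)-2-vinyloxirane; 11 triethyl phosphonoacetate
Product: 13 diethyl [(5S)-2-oxo-5-vinyloxolan-3-yl]phosphonate (both C3 epimers), via hydroxy phosphonoester 12 (not isolated)
Conditions: NaOEt, EtOH, 70 °C; aq. HCl work-up
Reagents that add atoms: none
Why: SN2 opening of the epoxide at its unhindered CH2 terminus by the phosphonoacetate anion and lactonisation of the alkoxide (malonate-type epoxide opening) leave C8 untouched, so its configuration comes from 10.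

Step 6
Reactants: 13 α-phosphono lactone; 9 dienal
Product: 14 (3E,5S)-3-[(4Z)-4-[(tert-butyldimethylsilyloxy)methyl]hepta-4,6-dienylidene]-5-vinyloxolan-2-one
Conditions: NaH, THF, 0 °C; then 9, 0 to 23 °C
Reagents that add atoms: none
Why: Horner–Wadsworth–Emmons olefination of an α-phosphono-γ-butyrolactone gives mainly the E-alkylidene lactone (C2 cis to C9), which is the cis C1=C10 ring alkene with C14 at the carboxyl level.

Step 7
Reactants: 14 alkylidene lactone
Product: 16 (3S,5E,9Z)-9-[(tert-butyldimethylsilyloxy)methyl]-5-(hydroxymethyl)dodeca-1,5,9,11-tetraen-3-ol, via lactol 15 (not isolated)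
Conditions: i-Bu2AlH (4 equiv), CH2Cl2, −78 to 0 °C; Rochelle salt work-up
Reagents that add atoms: none
Why: 1,2-Reduction of the lactone through its lactol opens the temporary ring and frees C14–OH and C8–OH in one operation.

Step 8
Reactants: 16 diol
Product: 17 (3S,5E,9Z)-9-[(tert-butyldimethylsilyloxy)methyl]-5-[(tert-butyldiphenylsilyloxy)methyl]dodeca-1,5,9,11-tetraen-3-ol
Conditions: TBDPSCl (1.05 equiv), imidazole, CH2Cl2, −20 to 0 °C
Reagents that add atoms: tert-butyldiphenylsilyl chloride, CC(C)(C)[Si](Cl)(c1ccccc1)c1ccccc1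
Why: The bulky silyl chloride should silylate the primary allylic hydroxyl (C14) and leave the secondary C8–OH free.

Step 9
Reactants: 17 tetraenol
Product: 18 (1S)-cyclodeca-2,4,8-trien-1-ol with CH2OTBS on C5 and CH2OTBDPS on C9 (germacrane: C8–OH, C6=C7 cis, C4=C5 trans, C1=C10 cis)
Conditions: second-generation Grubbs catalyst (10 mol %), CH2Cl2 (1 mM), 40 °C
Reagents that add atoms: none
Why: Ring-closing metathesis joins the vinyl group of the allylic alcohol to the terminal vinyl of the diene, the trisubstituted alkenes being inert; the new C6=C7 bond should be cis because a trans,trans-1,3-diene is badly strained in a ten-membered ring.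

Step 10
Reactants: 18 macrocyclic trienol; 19 propiolic acid
Product: 20 propiolate ester of 18 at C8–O
Conditions: DCC, CH2Cl2, −20 to 0 °C
Reagents that add atoms: none
Why: Carbodiimide (Steglich-type) esterification without DMAP, which would add to the ynoate, acylates the only free hydroxyl with retention at C8.

Step 11
Reactants: 20 trienyl propiolate
Product: 23 (7R,8S)-trans-fused α-methylene-γ-lactone with free C15–OH and C14–OTBDPS (C1=C10 cis, C4=C5 trans), via vinylstannane 21 (not isolated), via bis-silyl lactone 22 (not isolated)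
Conditions: Bu3SnH (1.3 equiv) and AIBN (0.2 equiv) by syringe pump, PhH (2 mM), 80 °C; then HCl (0.5 M in MeOH), 0 to 23 °C
Reagents that add atoms: none
Why: Bu3Sn• adds reversibly to the terminal alkyne carbon C13, the α-carbonyl vinyl radical at C11 adds to C7 at the end of the ring 4,6-diene (5-exo-trig, the only ring closed), and the C4–C5–C6 allyl radical takes hydrogen from Bu3SnH at C6; methanolic HCl then cleaves the vinyl C–Sn bond (giving C11=C13H2) and the primary TBS ether while the TBDPS ether stays. The closest known reaction type is the tin-hydride-mediated radical cyclisation of allylic propiolates to α-stannylmethylene-γ-butyrolactones, followed by protodestannylation. C7 is set by the substrate: in the 6,7-cis ring alkene C8–H lies in the alkene plane (allylic 1,3-strain), so O8 and ring carbon C9 sit on opposite faces, the tethered radical must add to the O8 face of C7, and C6 and C9 end trans on the lactone (7R from 8S). The step needs attack at C7 rather than C6 or the 1(10)-alkene, and hydrogen delivery to C6 rather than C4: only attack at the diene terminus gives an allyl radical through a five-membered transition state, and C6 is the less substituted terminus whose reduction leaves the more substituted 4,5-alkene. Reversible stannyl addition lets the minor s-cis ester rotamer be drained by cyclisation, slow addition of the hydride limits direct reduction of the vinyl radical, and the 4,5-trans geometry is expected to be retained because the allyl radical keeps its configuration on the time scale of hydrogen transfer.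

Step 12
Reactants: 24 (R)-3-bromo-2-hydroxy-2-methylpropanoic acid
Product: 26 (R)-3-chloro-2-hydroxy-2-methylpropanoic acid, via sodium glycidate 25 (not isolated)
Conditions: NaOH (2.1 equiv), H2O, 0 to 23 °C; then conc. HCl, 0 to 23 °C
Reagents that add atoms: hydrogen chloride, Cl
Why: Intramolecular Williamson closure to the glycidate and SN2 opening of the protonated epoxide by chloride at the CH2 terminus never touch C2, so the R configuration is kept.

Step 13
Reactants: 23 C15 alcohol; 26 (R)-chlorohydrin acid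
Product: 27 C15 ester of 23 with (R)-3-chloro-2-hydroxy-2-methylpropanoic acid (C14–OTBDPS)
Conditions: DIC, DMAP (10 mol %), CH2Cl2, 0 to 23 °C
Reagents that add atoms: none
Why: Steglich esterification; the primary allylic alcohol should react far faster than the hindered tertiary hydroxyl of the acid.

Step 14
Reactants: 27 silyl-protected ester
Product: 28 target CNP0239315.1
Conditions: HF·pyridine, THF/pyridine, 0 to 23 °C
Reagents that add atoms: none
Why: Fluoride-mediated desilylation under buffered acidic conditions should free C14–OH without harming the α-methylene lactone or the chlorohydrin ester.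

**Compound list**

1 | propargyl alcohol | C#CCO | starting material
2 | 2-(2-bromoethyl)-1,3-dioxolane | BrCCC1OCCO1 | starting material
3 | [2-(1,3-dioxolan-2-yl)ethyl]magnesium bromide | Br[Mg]CCC1OCCO1 | intermediate
4 | (Z)-[3-(bromomagnesiooxy)-2-[2-(1,3-dioxolan-2-yl)ethyl]prop-1-enyl]magnesium bromide | Br[Mg]OC/C(CCC1OCCO1)=C\[Mg]Br | intermediate
5 | (Z)-2-[2-(1,3-dioxolan-2-yl)ethyl]-3-iodoprop-2-en-1-ol | OC/C(CCC1OCCO1)=C\I | intermediate
6 | (Z)-tert-butyl{[2-[2-(1,3-dioxolan-2-yl)ethyl]-3-iodoprop-2-enyl]oxy}dimethylsilane | CC(C)(C)[Si](C)(C)OC/C(CCC1OCCO1)=C\I | intermediate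
7 | tributyl(vinyl)stannane | C=C[Sn](CCCC)(CCCC)CCCC | starting material
8 | (Z)-tert-butyl{[2-[2-(1,3-dioxolan-2-yl)ethyl]penta-2,4-dienyl]oxy}dimethylsilane | CC(C)(C)[Si](C)(C)OC/C(CCC1OCCO1)=C\C=C | intermediate
9 | (Z)-4-[(tert-butyldimethylsilyloxy)methyl]hepta-4,6-dienal | CC(C)(C)[Si](C)(C)OC/C(CCC=O)=C\C=C | intermediate
10 | (R)-2-vinyloxirane | C=C[C@@H]1CO1 | starting material
11 | triethyl phosphonoacetate | CCOC(=O)CP(=O)(OCC)OCC | starting material
12 | ethyl (4S)-2-(diethoxyphosphoryl)-4-hydroxyhex-5-enoate | CCOC(=O)C(C[C@H](O)C=C)P(=O)(OCC)OCC | intermediate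
13 | diethyl [(5S)-2-oxo-5-vinyloxolan-3-yl]phosphonate | CCOP(=O)(OCC)C1C[C@@H](C=C)OC1=O | intermediate
14 | (3E,5S)-3-[(4Z)-4-[(tert-butyldimethylsilyloxy)methyl]hepta-4,6-dienylidene]-5-vinyloxolan-2-one | O=C1O[C@H](C=C)C/C1=C\CC/C(CO[Si](C)(C)C(C)(C)C)=C/C=C | intermediate
15 | lactol of 14 (oxolan-2-ol) | OC1O[C@H](C=C)C/C1=C\CC/C(CO[Si](C)(C)C(C)(C)C)=C/C=C | intermediate
16 | (3S,5E,9Z)-9-[(tert-butyldimethylsilyloxy)methyl]-5-(hydroxymethyl)dodeca-1,5,9,11-tetraen-3-ol | C=C[C@@H](O)C/C(CO)=C\CC/C(CO[Si](C)(C)C(C)(C)C)=C/C=C | intermediate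
17 | (3S,5E,9Z)-9-[(tert-butyldimethylsilyloxy)methyl]-5-[(tert-butyldiphenylsilyloxy)methyl]dodeca-1,5,9,11-tetraen-3-ol | C=C[C@@H](O)C/C(CO[Si](c1ccccc1)(c1ccccc1)C(C)(C)C)=C\CC/C(CO[Si](C)(C)C(C)(C)C)=C/C=C | intermediate
18 | (1S)-5-[(tert-butyldimethylsilyloxy)methyl]-9-[(tert-butyldiphenylsilyloxy)methyl]cyclodeca-2,4,8-trien-1-ol (C6=C7 cis, C4=C5 trans, C1=C10 cis) | O[C@H]1C/C(CO[Si](c2ccccc2)(c2ccccc2)C(C)(C)C)=C\CC/C(CO[Si](C)(C)C(C)(C)C)=C/C=C\1 | intermediate
19 | propiolic acid | C#CC(=O)O | starting material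
20 | propiolate ester of 18 | C#CC(=O)O[C@H]1C/C(CO[Si](c2ccccc2)(c2ccccc2)C(C)(C)C)=C\CC/C(CO[Si](C)(C)C(C)(C)C)=C/C=C\1 | intermediate
21 | trans-fused α-[(tributylstannyl)methylene] lactone, bis-silyl ether | CCCC[Sn](CCCC)(CCCC)C=C1C(=O)O[C@H]2C/C(CO[Si](c3ccccc3)(c3ccccc3)C(C)(C)C)=C\CC/C(CO[Si](C)(C)C(C)(C)C)=C/C[C@H]12 | intermediate
22 | trans-fused α-methylene lactone, C14–OTBDPS, C15–OTBS | C=C1C(=O)O[C@H]2C/C(CO[Si](c3ccccc3)(c3ccccc3)C(C)(C)C)=C\CC/C(CO[Si](C)(C)C(C)(C)C)=C/C[C@H]12 | intermediate
23 | trans-fused α-methylene lactone, C14–OTBDPS, C15–OH | C=C1C(=O)O[C@H]2C/C(CO[Si](c3ccccc3)(c3ccccc3)C(C)(C)C)=C\CC/C(CO)=C/C[C@H]12 | intermediate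
24 | (R)-3-bromo-2-hydroxy-2-methylpropanoic acid | OC(=O)[C@@](C)(O)CBr | starting material
25 | sodium (S)-2-methyloxirane-2-carboxylate | [Na+].[O-]C(=O)[C@]1(C)CO1 | intermediate
26 | (R)-3-chloro-2-hydroxy-2-methylpropanoic acid | OC(=O)[C@@](C)(O)CCl | intermediate
27 | C15 (R)-3-chloro-2-hydroxy-2-methylpropanoate of 23 | C=C1C(=O)O[C@H]2C/C(CO[Si](c3ccccc3)(c3ccccc3)C(C)(C)C)=C\CC/C(COC(=O)[C@@](C)(O)CCl)=C/C[C@H]12 | intermediate
28 | CNP0239315.1 | C=C1C(=O)O[C@H]2C/C(CO)=C\CC/C(COC(=O)[C@@](C)(O)CCl)=C/C[C@H]12 | target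

**Totals.** 14 steps in all; the longest linear sequence is 12 steps (steps 1–4, 6–11, 13, 14).

**Steps most likely to fail**

Step 11. The vinyl radical may be reduced by the tin hydride before the ester turns into the s-cis rotamer that can close (net hydrostannation of the alkyne), or the allyl radical may take hydrogen at C4. The fallback keeps the C7–C11 ring closure but uses an acetal tether, which has no rotamer barrier. It sets out from 18: acetal exchange with 3,3-diethoxyprop-1-yne (PPTS, toluene, 60 °C) gives the mixed propargylic acetal F1. Bu3SnH and AIBN (PhH, 80 °C) close it by stannyl-radical enyne cyclisation to the bicyclic ethoxy acetal F2. PPTS in wet acetone removes tin and ethanol to give the α-methylene lactol F3. MnO2 in CH2Cl2 oxidises the allylic lactol and returns to the route at 22, which the acid treatment of step 11 turns into 23.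

Step 9. Chain growth by intermolecular metathesis may outrun closure of the strained ten-membered triene, or the ring may close to the 6,7-trans isomer. The fallback closes the ring at C1=C10 by an intramolecular Horner–Wadsworth–Emmons reaction after the C5–C6 bond has been made by cross-coupling. It sets out from 6 and 11: 11 and (R)-2-ethynyloxirane (NaOEt, EtOH) give the ethynyl phosphono lactone F4. Sonogashira coupling with 6 (PdCl2(PPh3)2, CuI, i-Pr2NH) gives the enyne F5. Zinc activated with Cu(OAc)2 and AgNO3 (MeOH/H2O) reduces the alkyne to the 6,7-cis diene F6. Er(OTf)3 in wet MeNO2 frees the aldehyde F7. LiCl and DBU in MeCN at high dilution close the bridged alkylidene lactone F8. i-Bu2AlH gives the ring diol F9, and TBDPSCl with imidazole silylates its primary hydroxyl to return to the route at 18.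

Step 13. The activated acid may acylate its own free tertiary hydroxyl, and the chlorohydrin may lose HCl to the glycidate under the basic acylation conditions. The fallback introduces chloride after the ester bond. It sets out from 23 and 25: acidification of 25 gives (S)-2-methyloxirane-2-carboxylic acid F10, which has no free hydroxyl. DIC and DMAP couple it with 23 to the glycidate ester F11. Pyridinium chloride in CH2Cl2 opens the epoxide at its CH2 terminus and returns to the route at 27.

Further compounds
F1 | step 11 | mixed acetal of 18 with 3,3-diethoxyprop-1-yne | C#CC(OCC)O[C@H]1C/C(CO[Si](c2ccccc2)(c2ccccc2)C(C)(C)C)=C\CC/C(CO[Si](C)(C)C(C)(C)C)=C/C=C\1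
F2 | step 11 | bicyclic 2-ethoxy-3-[(tributylstannyl)methylene]oxolane | CCCC[Sn](CCCC)(CCCC)C=C1C(OCC)O[C@H]2C/C(CO[Si](c3ccccc3)(c3ccccc3)C(C)(C)C)=C\CC/C(CO[Si](C)(C)C(C)(C)C)=C/C[C@H]12
F3 | step 11 | α-methylene lactol | C=C1C(O)O[C@H]2C/C(CO[Si](c3ccccc3)(c3ccccc3)C(C)(C)C)=C\CC/C(CO[Si](C)(C)C(C)(C)C)=C/C[C@H]12
F4 | step 9 | diethyl [(5S)-5-ethynyl-2-oxooxolan-3-yl]phosphonate | CCOP(=O)(OCC)C1C[C@@H](C#C)OC1=O
F5 | step 9 | enyne from 6 and F4 | CCOP(=O)(OCC)C1C[C@@H](C#C/C=C(\CO[Si](C)(C)C(C)(C)C)CCC2OCCO2)OC1=O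
F6 | step 9 | 6,7-cis diene phosphono lactone | CCOP(=O)(OCC)C1C[C@@H](/C=C\C=C(/CO[Si](C)(C)C(C)(C)C)CCC2OCCO2)OC1=O
F7 | step 9 | aldehyde phosphono lactone | CCOP(=O)(OCC)C1C[C@@H](/C=C\C=C(/CO[Si](C)(C)C(C)(C)C)CCC=O)OC1=O
F8 | step 9 | bridged macrocyclic alkylidene lactone (C14 to O8) | O=C1O[C@H]2C/C1=C\CC/C(CO[Si](C)(C)C(C)(C)C)=C/C=C\2
F9 | step 9 | macrocyclic diol (C8–OH, C14–OH, C15–OTBS) | O[C@H]1C/C(CO)=C\CC/C(CO[Si](C)(C)C(C)(C)C)=C/C=C\1
F10 | step 13 | (S)-2-methyloxirane-2-carboxylic acid | OC(=O)[C@]1(C)CO1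
F11 | step 13 | C15 (S)-2-methylglycidate of 23 | C=C1C(=O)O[C@H]2C/C(CO[Si](c3ccccc3)(c3ccccc3)C(C)(C)C)=C\CC/C(COC(=O)[C@]3(C)CO3)=C/C[C@H]12
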